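**Retrosynthetic overview**

- Feature: in the cyclohexenone ring the oxygen atoms on C1 (carbonyl) and C4 (carbinol) stand 1,4 to each other across the C2=C3 double bond, on the ring face opposite to the cis-diol at C5 and the fully substituted C6. This is the footprint of a 2,3-dioxabicyclo[2.2.2]oct-5-ene formed from a cyclohexa-1,3-diene and singlet oxygen, anti to a protected ipso,ortho cis-diol.
- Disconnections: C1 ketone from the C1 carbinol; side-chain C2'–C3' bond by B-alkyl Suzuki coupling of a C6 vinyl group (C1' is the former ester carbon) with (Z)-1-bromopentadec-6-ene (Wittig, from 1-bromononane and 6-bromohexan-1-ol); C1–O and C4–O by [4+2] photooxygenation.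
- O1 and O4 are told apart by tying O1 to the side-chain carbon in a 4-methoxybenzylidene acetal (later a 4-methoxybenzyl ether), while O4 becomes a silyl ether.
- Ring order: the carbocycle comes intact from benzoic acid by microbial ipso,ortho-dihydroxylation (sets C5 and C6); the dioxolane is closed next; the 1,2-dioxene bridge is closed in the key step (sets C1 and C4) and opened again by reduction.

Key step: step 4

Numbering: ring atoms are numbered as in the target throughout (C1 carbonyl carbon, C2=C3, C4, C5, C6 quaternary); the side chain is C1'–C17' counted from the ring. The target is (4S,5R,6R) with an 8'Z alkene.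
Assumption: oxidation of benzoate by the blocked mutant Ralstonia eutropha B9 is taken to deliver the (1S,6R) diol acid, whose C1 and C6 become C6 and C5 of the target in the required configuration.

**Route**

Step 1
Reactants: 1 benzoic acid (fed as sodium benzoate)
Product: 2 (1S,6R)-1,6-dihydroxycyclohexa-2,4-diene-1-carboxylic acid
Conditions: Ralstonia eutropha B9 whole cells, fructose/mineral-salts medium, air, pH 7, 30 °C; then pH 3 (0 °C), EtOAc
Reagents that add atoms: dioxygen, O=O
Why: enzymatic arene cis-dihydroxylation, in which benzoate 1,2-dioxygenase delivers both atoms of O2 to the ipso and ortho carbons from one face, the mutant cannot dehydrogenate the diol, the enzyme fixes both stereocentres (C6 and C5 of the target), and the two hydrogens come from the cells' cofactor pool, regenerated from fructose.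

Step 2
Reactants: 2 (1S,6R)-diol acid
Product: 3 methyl (1S,6R)-1,6-dihydroxycyclohexa-2,4-diene-1-carboxylate
Conditions: Me3SiCHN2, MeOH/PhMe, 0 °C
Reagents that add atoms: trimethylsilyldiazomethane, C[Si](C)(C)C=[N+]=[N-]
Why: diazoalkane O-methylation of the carboxylic acid is neutral and cold, so the acid-labile dienediol should neither dehydrate nor aromatise and no stereocentre is touched.

Step 3
Reactants: 3 methyl ester diol
Product: 4 methyl (3aS,7aR)-2,2-dimethyl-3a,7a-dihydro-1,3-benzodioxole-3a-carboxylate (5,6-O-isopropylidene derivative of 3)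
Conditions: Me2C(OMe)2, TsOH·H2O (cat.), acetone, 0 °C → rt; Et3N quench
Reagents that add atoms: 2,2-dimethoxypropane, COC(C)(C)OC
Why: acid-catalysed transacetalisation (acetonide formation) closes the cis-fused 1,3-dioxolane on the cis-diol, and the ester on C6 disfavours ionisation of the allylic C–O bonds so that aromatisation should stay slow under catalytic acid.

Step 4
Reactants: 4 diene acetonide ester
Product: 5 anti endoperoxide: methyl 1,4-epidioxy-5,6-(isopropylidenedioxy)cyclohex-2-ene-6-carboxylate (2,3-dioxabicyclo[2.2.2]oct-5-ene core, O–O bridge from C1 to C4 on the face opposite the dioxolane)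
Conditions: O2, tetraphenylporphyrin (cat.), CH2Cl2, visible light (white LED), −20 → 0 °C
Reagents that add atoms: dioxygen, O=O
Why: Energy transfer from the excited porphyrin gives singlet oxygen, which adds across C1 and C4 of the ring-locked s-cis C1=C2–C3=C4 diene of 4 in a concerted suprafacial [4+2] cycloaddition, forming the C1–O and C4–O bonds together and moving the double bond to C2=C3. The closest known reaction type is the anti-selective photooxygenation of acetonide-protected arene cis-dihydrodiols to bicyclic endoperoxides. The 1,2-dioxene ring closes as the two-atom O–O bridge of the bicyclo[2.2.2]octene, both ends bonding in the same cycloaddition event and not by a stepwise cyclisation. The configurations at C1 and C4 are set together by the face of attack, which the existing C5/C6 stereocentres dictate through the cis-fused dioxolane: its two oxygen atoms and endo methyl group shield one face, so both C–O bonds form trans to O5 and O6. The step needs π-facial selectivity and chemoselectivity for [4+2] over ene or [2+2] modes; the first comes from the dioxolane, the second from the cisoid cyclic diene, which should react far faster than the lone allylic C5–H, and from the ester sitting on sp3 C6, where it does not deactivate the diene. Low temperature and an amine-free work-up should keep the peroxide from Kornblum–DeLaMare isomerisation before it is reduced.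

Step 5
Reactants: 5 endoperoxide ester
Product: 6 triol: 6-(hydroxymethyl)-5,6-O-isopropylidenecyclohex-2-ene-1,4,5,6-tetrol, with O1–H, O4–H and CH2OH on one face and the dioxolane on the other
Conditions: LiAlH4, THF, −20 → 0 °C; aq. NaOH work-up
Reagents that add atoms: none
Why: hydride reduces the ester to the primary alcohol and cleaves the weak O–O bond (hydride reduction of a dialkyl peroxide) in one operation, and since neither the C1–O nor the C4–O bond is broken the cis-1,4-diol keeps the configuration set in step 4.

Step 6
Reactants: 6 triol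
Product: 7 4-methoxybenzylidene acetal bridging O1 and O1' (cis-fused 1,3-dioxane), O4–H free
Conditions: 4-MeOC6H4CH(OMe)2, PPTS (cat.), 4 Å MS, CH2Cl2, rt
Reagents that add atoms: 4-methoxybenzaldehyde dimethyl acetal, COC(OC)c1ccc(OC)cc1
Why: acid-catalysed transacetalisation under thermodynamic control closes the six-membered 1,3-dioxane on the cis-disposed O1/O1' pair in preference to a seven-membered ring through O4, and the weak pyridinium acid leaves the isopropylidene acetal in place, so O4–H remains the only free hydroxyl.

Step 7
Reactants: 7 benzylidene acetal alcohol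
Product: 8 O4-tert-butyldimethylsilyl ether of 7
Conditions: TBSCl, imidazole, DMF, rt
Reagents that add atoms: tert-butyldimethylsilyl chloride, CC(C)(C)[Si](C)(C)Cl
Why: standard silyl ether formation on the only free hydroxyl, an unhindered secondary allylic alcohol.

Step 8
Reactants: 8 silyl ether acetal
Product: 9 primary alcohol with O1 as 4-methoxybenzyl ether, O4 as TBS ether and the 5,6-acetonide
Conditions: i-Bu2AlH, CH2Cl2, −78 → 0 °C; aq. KNaC4H4O6 work-up
Reagents that add atoms: none
Why: reductive opening of a 4-methoxybenzylidene acetal, in which i-Bu2AlH coordinates the less hindered primary acetal oxygen O1', the aryl-stabilised oxocarbenium ion is reduced and the 4-methoxybenzyl group stays on secondary O1 while the primary alcohol is released; the isopropylidene acetal lacks that stabilisation and should not open at this temperature.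

Step 9
Reactants: 9 primary alcohol
Product: 10 aldehyde (C6–CHO) with O1-PMB, O4-TBS and the 5,6-acetonide
Conditions: Dess–Martin periodinane, pyridine, CH2Cl2, 0 °C → rt
Reagents that add atoms: none
Why: Dess–Martin oxidation of the neopentyl-type primary alcohol stops at the aldehyde, which has no α-hydrogen and therefore cannot epimerise or eliminate.

Step 10
Reactants: 10 aldehyde
Product: 11 C6-vinyl compound with O1-PMB, O4-TBS and the 5,6-acetonide
Conditions: Ph3PCH3Br, KN(SiMe3)2, THF, 0 °C; then 10, 0 °C → rt
Reagents that add atoms: methyltriphenylphosphonium bromide, C[P+](c1ccccc1)(c1ccccc1)c1ccccc1.[Br-]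
Why: Wittig methylenation with the small unstabilised ylide works on hindered, non-enolisable aldehydes and turns the former carboxyl carbon into C1' of the side chain.

Step 11
Reactants: 12 1-bromononane
Product: 13 nonyltriphenylphosphonium bromide
Conditions: PPh3, MeCN, reflux
Reagents that add atoms: triphenylphosphine, c1ccc(cc1)P(c1ccccc1)c1ccccc1
Why: SN2 quaternisation of the phosphine by the primary bromide.

Step 12
Reactants: 14 6-bromohexan-1-ol
Product: 15 6-bromohexanal
Conditions: TEMPO (cat.), PhI(OAc)2, CH2Cl2, rt
Reagents that add atoms: none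
Why: TEMPO-catalysed oxoammonium oxidation takes the primary alcohol to the aldehyde without over-oxidation and leaves the alkyl bromide alone.

Step 13
Reactants: 13 nonyltriphenylphosphonium bromide; 15 6-bromohexanal
Product: 17 (Z)-1-bromopentadec-6-ene, via nonylidenetriphenylphosphorane 16 (not isolated)
Conditions: NaN(SiMe3)2, THF, 0 °C; then 15, −78 °C → rt
Reagents that add atoms: none
Why: salt-free Wittig olefination of a non-stabilised ylide passes through the kinetically favoured cis-oxaphosphetane and should give the Z alkene, and at −78 °C carbonyl addition outruns alkylation of the ylide by the primary bromide.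

Step 14
Reactants: 11 C6-vinyl compound; 17 (Z)-1-bromopentadec-6-ene
Product: 19 C6-[(8Z)-heptadec-8-enyl] compound with O1-PMB and O4-TBS and the 5,6-acetonide, via B-alkyl-9-BBN borane 18 (not isolated)
Conditions: 9-BBN, THF, 0 → 45 °C; then 17, Pd(OAc)2 (cat.), PCy3 (cat.), K3PO4·H2O, THF, rt
Reagents that add atoms: 9-borabicyclo[3.3.1]nonane (9-BBN), [H]B1C2CCCC1CCC2 (its boron and ring carbons stay in 18 and leave again on the way to 19; only its hydrogen remains in 19)
Why: 9-BBN hydroborates the monosubstituted vinyl group at its terminal carbon much faster than the hindered ring cis-alkene, and the primary alkylborane then undergoes B-alkyl Suzuki–Miyaura coupling with the primary bromide under conditions (zerovalent palladium with the electron-rich PCy3) in which oxidative addition to the C(sp3)–Br bond and transmetalation should outpace β-hydride elimination, the Z alkene of 17 being a spectator.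

Step 15
Reactants: 19 coupled PMB ether
Product: 20 C1 alcohol with O4-TBS, the 5,6-acetonide and the full side chain
Conditions: DDQ, CH2Cl2/aq. pH 7 buffer (KH2PO4/K2HPO4), 0 °C
Reagents that add atoms: none
Why: oxidative cleavage of the 4-methoxybenzyl ether by hydride abstraction at its electron-rich benzylic carbon and hydrolysis of the oxocarbenium ion frees O1–H without touching the silyl ether, the acetal or the unactivated alkenes, and any further oxidation of the liberated allylic alcohol would lead to the product of step 16.

Step 16
Reactants: 20 C1 alcohol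
Product: 21 enone: 4-O-TBS-5,6-O-isopropylidene derivative of the target
Conditions: Dess–Martin periodinane, pyridine, CH2Cl2, 0 °C → rt
Reagents that add atoms: none
Why: Dess–Martin oxidation of the free allylic C1 carbinol gives the conjugated enone, erasing on purpose the C1 stereocentre made in step 4 while C4, C5 and C6 are untouched.

Step 17
Reactants: 21 protected enone
Product: 22 pleiogenone A, (4S,5R,6R)-6-[(8Z)-heptadec-8-en-1-yl]-4,5,6-trihydroxycyclohex-2-en-1-one
Conditions: TFA/H2O/THF, 0 °C → rt
Reagents that add atoms: none
Why: aqueous acid hydrolyses the silyl ether at the Si–O bond and the isopropylidene acetal at its acetal carbon, so no bond to C4, C5 or C6 is broken and their configurations carry over to the target, while the isolated Z alkene should not be protonated under these conditions.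

**Compound list**

1 | benzoic acid | OC(=O)c1ccccc1 | starting material
2 | (1S,6R)-1,6-dihydroxycyclohexa-2,4-diene-1-carboxylic acid | OC(=O)[C@]1(O)C=CC=C[C@H]1O | intermediate
3 | methyl (1S,6R)-1,6-dihydroxycyclohexa-2,4-diene-1-carboxylate | COC(=O)[C@]1(O)C=CC=C[C@H]1O | intermediate
4 | methyl (3aS,7aR)-2,2-dimethyl-3a,7a-dihydro-1,3-benzodioxole-3a-carboxylate | COC(=O)[C@]1(OC(C)(C)O2)C=CC=C[C@H]12 | intermediate
5 | anti endoperoxide, C1–O–O–C4 bridge trans to the dioxolane | COC(=O)[C@]1(OC(C)(C)O2)[C@H](OO3)C=C[C@H]3[C@H]12 | intermediate
6 | triol: 6-(hydroxymethyl)-5,6-O-isopropylidenecyclohex-2-ene-1,4,5,6-tetrol (O1, O4, CH2OH cis; dioxolane trans) | OC[C@]1(OC(C)(C)O2)[C@H](O)C=C[C@H](O)[C@H]12 | intermediate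
7 | O1,O1'-(4-methoxybenzylidene) acetal of 6 (acetal carbon: either epimer) | COc1ccc(cc1)C3OC[C@]1(OC(C)(C)O2)[C@H](O3)C=C[C@H](O)[C@H]12 | intermediate
8 | O4-TBS ether of 7 | COc1ccc(cc1)C3OC[C@]1(OC(C)(C)O2)[C@H](O3)C=C[C@H](O[Si](C)(C)C(C)(C)C)[C@H]12 | intermediate
9 | primary alcohol, O1-PMB, O4-TBS, 5,6-acetonide | OC[C@]1(OC(C)(C)O2)[C@H](OCc3ccc(OC)cc3)C=C[C@H](O[Si](C)(C)C(C)(C)C)[C@H]12 | intermediate
10 | aldehyde, O1-PMB, O4-TBS, 5,6-acetonide | O=C[C@]1(OC(C)(C)O2)[C@H](OCc3ccc(OC)cc3)C=C[C@H](O[Si](C)(C)C(C)(C)C)[C@H]12 | intermediate
11 | C6-vinyl compound, O1-PMB, O4-TBS, 5,6-acetonide | C=C[C@]1(OC(C)(C)O2)[C@H](OCc3ccc(OC)cc3)C=C[C@H](O[Si](C)(C)C(C)(C)C)[C@H]12 | intermediate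
12 | 1-bromononane | CCCCCCCCCBr | starting material
13 | nonyltriphenylphosphonium bromide | CCCCCCCCC[P+](c1ccccc1)(c1ccccc1)c1ccccc1.[Br-] | intermediate
14 | 6-bromohexan-1-ol | OCCCCCCBr | starting material
15 | 6-bromohexanal | O=CCCCCCBr | intermediate
16 | nonylidenetriphenylphosphorane | CCCCCCCCC=P(c1ccccc1)(c1ccccc1)c1ccccc1 | intermediate
17 | (Z)-1-bromopentadec-6-ene | CCCCCCCC/C=C\CCCCCBr | intermediate
18 | B-alkyl-9-BBN borane: 9-[2-(ring C6)ethyl]-9-borabicyclo[3.3.1]nonane | C1CC2CCCC(C1)B2CC[C@]1(OC(C)(C)O2)[C@H](OCc3ccc(OC)cc3)C=C[C@H](O[Si](C)(C)C(C)(C)C)[C@H]12 | intermediate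
19 | C6-[(8Z)-heptadec-8-enyl] compound, O1-PMB, O4-TBS, 5,6-acetonide | CCCCCCCC/C=C\CCCCCCC[C@]1(OC(C)(C)O2)[C@H](OCc3ccc(OC)cc3)C=C[C@H](O[Si](C)(C)C(C)(C)C)[C@H]12 | intermediate
20 | C1 alcohol, O4-TBS, 5,6-acetonide | CCCCCCCC/C=C\CCCCCCC[C@]1(OC(C)(C)O2)[C@H](O)C=C[C@H](O[Si](C)(C)C(C)(C)C)[C@H]12 | intermediate
21 | enone, O4-TBS, 5,6-acetonide | CCCCCCCC/C=C\CCCCCCC[C@]1(OC(C)(C)O2)C(=O)C=C[C@H](O[Si](C)(C)C(C)(C)C)[C@H]12 | intermediate
22 | pleiogenone A | CCCCCCCC/C=C\CCCCCCC[C@]1(O)C(=O)C=C[C@H](O)[C@H]1O | target

**Step count and risks**

Total steps: 17. Longest linear sequence: 14 steps (steps 1–10 and 14–17); the side-chain bromide takes steps 11–13.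

Steps most likely to fail:

1. Step 4. Singlet oxygen may attack the dioxolane face in part, because the open face also carries the ester on C6, an ene reaction at C5–H may compete, and the peroxide may isomerise before it is reduced. Fallback: from 4, m-CPBA (NaHCO3, CH2Cl2, 0 °C) should epoxidise the less hindered C3=C4 bond anti to the dioxolane to give the vinyl epoxide F1. Pd(PPh3)4 (cat.) with AcOH in THF at 0 °C then opens it: zerovalent palladium ionises the allylic C3–O bond with inversion and acetate attacks C1 anti to the metal, so the net result is cis-1,4 and the hydroxy acetate F2 carries O1 and O4 both trans to the dioxolane. LiAlH4 in THF reduces ester and acetate together, and the route is rejoined at 6.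

2. Step 14. Hydroboration next to the quaternary carbon may be slow, the alkylpalladium intermediate may undergo β-hydride elimination, and a palladium hydride may isomerise the Z alkene. Fallback: from 11, hydroboration to 18 as before, followed by oxidative work-up (NaBO3·4H2O, THF/H2O), gives the primary alcohol F3. TsCl in pyridine gives the tosylate F4. The bromide 17 and Mg in THF give (Z)-pentadec-6-enylmagnesium bromide F5, and Li2CuCl4-catalysed sp3–sp3 coupling of F4 with F5 (THF, −78 °C → rt) returns to 19.

3. Step 8. The hydride may open the benzylidene acetal the other way, leaving the benzyl group on O1', or may begin to open the isopropylidene acetal. Fallback: from 6, TBSCl (2 equiv) and imidazole in DMF should silylate the two accessible hydroxyls O1'–H and O4–H and leave the hindered O1–H free, giving the bis-silyl ether F6. 4-Methoxybenzyl trichloroacetimidate with catalytic La(OTf)3 in toluene (non-basic, so no silyl migration) gives the 4-methoxybenzyl ether F7. HF·pyridine in pyridine/THF at 0 °C removes the primary silyl ether faster than the secondary one and returns to 9.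

Further compounds
F1 | step 4 | vinyl epoxide: methyl 3,4-epoxy-5,6-(isopropylidenedioxy)cyclohex-1-ene-6-carboxylate, epoxide trans to the dioxolane | COC(=O)[C@]1(OC(C)(C)O2)C=C[C@@H]3O[C@@H]3[C@H]12
F2 | step 4 | hydroxy acetate: C1–OAc and C4–OH cis to each other, trans to the dioxolane | COC(=O)[C@]1(OC(C)(C)O2)[C@H](OC(C)=O)C=C[C@H](O)[C@H]12
F3 | step 14 | primary alcohol C6–CH2CH2OH, O1-PMB, O4-TBS, 5,6-acetonide | OCC[C@]1(OC(C)(C)O2)[C@H](OCc3ccc(OC)cc3)C=C[C@H](O[Si](C)(C)C(C)(C)C)[C@H]12
F4 | step 14 | tosylate of F3 | Cc1ccc(cc1)S(=O)(=O)OCC[C@]1(OC(C)(C)O2)[C@H](OCc3ccc(OC)cc3)C=C[C@H](O[Si](C)(C)C(C)(C)C)[C@H]12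
F5 | step 14 | (Z)-pentadec-6-enylmagnesium bromide | CCCCCCCC/C=C\CCCCC[Mg]Br
F6 | step 8 | O1',O4-bis-TBS ether of 6, O1–H free | CC(C)(C)[Si](C)(C)OC[C@]1(OC(C)(C)O2)[C@H](O)C=C[C@H](O[Si](C)(C)C(C)(C)C)[C@H]12
F7 | step 8 | O1-PMB ether of F6 | CC(C)(C)[Si](C)(C)OC[C@]1(OC(C)(C)O2)[C@H](OCc3ccc(OC)cc3)C=C[C@H](O[Si](C)(C)C(C)(C)C)[C@H]12
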